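Colleague, you want a quick number for the two flasks below, and your hunch is that Monday's warm flask ends richest in E. I would bet against that.

| flask | Q | L | temperature | remark | time |
|---|---|---|---|---|---|
| elm | 0.020 M | 0.020 M | 6 °C | run made earlier |  |
| cedar | 0.020 M | 0.045 M | 20 °C | run made earlier |  |
| Saturday's | 0.020 M | 0.0300 M | 0 °C |  | 10 min |
| Monday's | 0.020 M | 0.0300 M | 25 °C |  | 10 min |

| run | time / min | Q / % | Z / % | G / % | E / % |
|---|---|---|---|---|---|
| elm | 0.667 | 98.0 | 3.4 | 0 | 0.4 |
| elm | 2.00 | 91.8 | 7.5 | 0 | 0 |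
| elm | 3.00 | 87.9 | 11.4 | 0.6 | 0 |
| elm | 5.00 | 81.6 | 15.9 | 1.5 | 0.5 |
| elm | 8.00 | 73.2 | 21.4 | 1.8 | 1.7 |
| elm | 10.0 | 69.1 | 26.2 | 2.2 | 2.3 |
| elm | 12.0 | 65.7 | 27.2 | 3.4 | 2.6 |
| cedar | 0.250 | 92.2 | 6.8 | 0.3 | 0.2 |
| cedar | 0.667 | 82.2 | 16.2 | 0.2 | 0.5 |
| cedar | 1.00 | 74.5 | 23.5 | 2.2 | 1.3 |
| cedar | 2.00 | 57.6 | 32.3 | 4.9 | 5.1 |
| cedar | 3.00 | 45.3 | 35.7 | 5.7 | 10.6 |
| cedar | 4.00 | 38.6 | 38.2 | 6.8 | 16.9 |

(readings scatter by 0.5 percentage points)

- which of these there is most of at the end, counted by the Q in it, Saturday's (Q / E / G / Z)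
- which of these there is most of at the end, counted by the Q in it, Monday's (Q / E / G / Z)
- the largest of these amounts at the end, in percent of the Q charged, Saturday's
- the largest of these amounts at the end, in percent of the Q charged, Monday's

Count in L. Both new flasks get 1.50 of L per unit of Q charged, and each Z holds one L, each G two. In the cedar run G per Z reads 0.152 at 2.00 min and 0.178 at 4.00 min, higher while L is being taken up. So I read G's loss as tied to L, and charge each E with 3 L. That makes L the limiting reagent on the way to E, since its charge is less than the 3 that full conversion takes. The E ceiling is the fraction of the Q charge that the L charge can pay for as E: the L charge, less Z, less twice G, all over 3. With cedar's last Z and G, 38.2 % and 6.8 %, as my estimate for Monday's, whose own I don't have, it comes to 32.7 %, below that Z. So I commit to Z on Monday, near 38.2 %.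

The forecast says Q at 71 % (67 % to 75 %) for Saturday's and E at 40 % (34 % to 47 %) for Monday's, adding “E and Z are close”. Its E lies above my estimated ceiling, and that is where we part.

    L + G → E (k = 8.10 M⁻¹ min⁻¹, Ea = 48.0 kJ mol⁻¹)
    Q + L → Z + X (k = 1.40 M⁻¹ min⁻¹, Ea = 54.0 kJ mol⁻¹)
    L + Z → G + X (k = 1.40 M⁻¹ min⁻¹, Ea = 51.0 kJ mol⁻¹)
    (constants at 0 °C)

Saturday's flask ends with Q at 69.4 %, Monday's with Z at 38.2 % and E at 26.4 %. At 10 min Monday's E stands 6.3 percentage points under the ceiling I reckoned from cedar's Z and G, with 12.1 % of its L left, and the half-life of that flask's slowest mode as it stands then, 11.2 min, is longer than the run. The neighbour at 40 °C, on the same charges, has 0.45 % of its L left, its own Z and G put the ceiling at 32.2 %, and its E stands at 31.9 %.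

The data were computed with made-up constants, noise included.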